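**Plan**

1. Numbering: furanone ring O1, C2(=O), C3(CH3), C4(OH), C5; chain C6 (=CH), C7 (stereocentre) to C18; then the 3-furyl ring. Retrosynthetic cuts, in order: a blocking allyl carboxylate on C3 (removed last), the exocyclic C5=C6 alkene (Horner–Wadsworth–Emmons), the ring bond C4–C5 (Dieckmann-type closure of the furan-2,4-dione ring), then C10–C11 and C16–C17 (two B-alkyl Suzuki couplings).
2. Enabling feature: in the furanone ring, C5 is at once the carbon on the ring oxygen O1, the α-carbon of the C4 carbonyl and the inner end of the exocyclic C5=C6 alkene. One phosphoryl group on C5 therefore first makes C5 the carbanion that closes the ring onto C4 and then leaves as phosphate when C5=C6 is formed. C3, acidic between C2 and C4, is kept quaternary by a second allyl ester that finally leaves as CO2.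
3. Forward order: triester precursor (steps 1–3) and ring closure (step 4); (E)-vinyl iodide and furyl arm (steps 5–8); (Z)-vinyl iodide (step 9); C7 building block (steps 10–11); chain union and oxidation (steps 12–13); olefination (step 14) and unmasking of the tetronic acid (step 15).
4. Stereochemistry: C7 (S) from an Evans allylation with the (R)-4-benzyl auxiliary; C15=C16 (E) from syn carboalumination; C11=C12 (Z) from a Stork–Zhao olefination, both carried through Suzuki couplings with retention; C5=C6 (Z) from the olefination, which places the C4 carbonyl trans to the chain.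

Key step: step 4

Remark: the target is taken as the 4-hydroxy (enol) tautomer drawn, with (S) at C7 and Z, Z, E geometry at C5=C6, C11=C12 and C15=C16 as read from the SMILES; the ring stereocentres formed at C3 and C5 on the way are left uncontrolled because both carbons are sp2 in the target.

**Route**

Step 1
Reactants: 1 2,2,5-trimethyl-1,3-dioxane-4,6-dione; 2 allyl alcohol
Product: 3 3-(allyloxy)-2-methyl-3-oxopropanoic acid
Conditions: 2 (3 equiv), toluene, 100 °C
Reagents that add atoms: none
Why: Alcoholysis of the cyclic acylal (Meldrum's acid ring opening) by allyl alcohol should give the malonic half ester with loss of acetone, the free acid being kept for the next esterification.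

Step 2
Reactants: 3 3-(allyloxy)-2-methyl-3-oxopropanoic acid; 4 diethyl (hydroxymethyl)phosphonate
Product: 5 1-allyl 3-[(diethoxyphosphoryl)methyl] 2-methylpropanedioate
Conditions: EDC·HCl (1.2 equiv), DMAP (0.1 equiv), CH2Cl2, 0 °C to rt
Reagents that add atoms: none
Why: Steglich esterification (carbodiimide with DMAP) should join the half acid to the primary hydroxyl of 4 under neutral conditions that leave the allyl ester and the phosphonate untouched.

Step 3
Reactants: 5 1-allyl 3-[(diethoxyphosphoryl)methyl] 2-methylpropanedioate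
Product: 6 1,1-diallyl 1-[(diethoxyphosphoryl)methyl] ethane-1,1,1-tricarboxylate
Conditions: NaH (1.1 equiv), THF, 0 °C; ClCO2CH2CH=CH2, 0 °C to rt
Reagents that add atoms: allyl chloroformate, C=CCOC(Cl)=O
Why: C-Acylation of the sodium malonate enolate by the chloroformate (Claisen-type acylation to a methanetricarboxylate) should make C3 quaternary, so that it carries no acidic hydrogen in the ring closure and bears two equivalent allyl esters.

Step 4
Reactants: 6 1,1-diallyl 1-[(diethoxyphosphoryl)methyl] ethane-1,1,1-tricarboxylate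
Product: 8 allyl 5-(diethoxyphosphoryl)-3-methyl-2,4-dioxotetrahydrofuran-3-carboxylate, via α-lithio phosphonate 7 (not isolated)
Conditions: LiN(iPr)2 (2.1 equiv), THF (0.02 M), −78 to −30 °C; then AcOH, −78 °C
Reagents that add atoms: none
Why: Proposed new method: LiN(iPr)2 removes the only acidic C–H of 6 (the P–CH2–O hydrogen, since C3 is quaternary), and the lithium carbanion 7, held by chelation between P=O and the ester carbonyls, attacks one of the two equivalent allyl ester carbonyls on C3 so that the C4–C5 bond closes the furan-2,4-dione ring with loss of allyloxide. The closest known reaction type is the Dieckmann (intramolecular Claisen) condensation in its phosphonate form, in which an α-phosphoryl carbanion is acylated by a tethered ester to a cyclic β-keto phosphonate; what is new is the α-acyloxy carbanion as nucleophile and a tetronic-acid-type ring as product. The ring closes in the 5-exo-trig mode (C5 attacks C4 while the C4=O bond stays outside the forming ring). The two new stereocentres (C3 and C5) are not controlled and need not be, because C5 becomes sp2 in step 14 and C3 in step 15. The step needs C5 and not C3 as the nucleophile, which the quaternary C3 secures, and 5-exo closure in preference to 3-exo attack on the nearer C2 carbonyl; should that 1,2-acyl shift occur, the alkoxide formed can still lactonise onto an allyl ester to the same compound 8, because the three carbonyl groups on C3 are interchangeable. The closure should be driven forward by deprotonation of the acidic C5–H of the β-keto phosphonate by the second equivalent of base.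

Step 5
Reactants: 9 furan-3-carbaldehyde
Product: 10 3-vinylfuran
Conditions: Ph3PCH3Br, KOtBu, Et2O, 0 °C to rt; distilled and kept as a solution in THF
Reagents that add atoms: methyltriphenylphosphonium bromide, C[P+](c1ccccc1)(c1ccccc1)c1ccccc1.[Br-]
Why: Wittig methylenation of the aromatic aldehyde should give the volatile vinylfuran, which is carried on as a solution.

Step 6
Reactants: 11 pent-4-yn-1-ol
Product: 13 (E)-5-iodo-4-methylpent-4-en-1-ol, via alkenylalane 12 (not isolated)
Conditions: AlMe3 (3 equiv), Cp2ZrCl2 (0.25 equiv), CH2Cl2, 0 °C to rt; then I2, THF, −30 to 0 °C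
Reagents that add atoms: trimethylaluminium, C[Al](C)C; iodine, II
Why: Zirconium-catalysed Negishi carboalumination should add methyl and aluminium syn across the terminal alkyne with methyl on the inner carbon, and iodinolysis of the C–Al bond with retention should give the (E)-vinyl iodide that fixes the C15=C16 geometry.

Step 7
Reactants: 10 3-vinylfuran; 13 (E)-5-iodo-4-methylpent-4-en-1-ol
Product: 15 (E)-7-(furan-3-yl)-4-methylhept-4-en-1-ol, via B-alkyl-9-BBN 14 (not isolated)
Conditions: 10, 9-BBN, THF, 0 °C to rt; then 13, Pd(dppf)Cl2 (5 mol %), Cs2CO3, DMF/H2O, rt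
Reagents that add atoms: none
Why: Anti-Markovnikov hydroboration of the vinyl group with 9-BBN followed by B-alkyl Suzuki–Miyaura coupling, which proceeds with retention at the vinyl iodide, should form C16–C17 without touching the furan or the free hydroxyl.

Step 8
Reactants: 15 (E)-7-(furan-3-yl)-4-methylhept-4-en-1-ol
Product: 16 (E)-7-(furan-3-yl)-4-methylhept-4-enal
Conditions: Dess–Martin periodinane, NaHCO3, CH2Cl2, 0 °C to rt
Reagents that add atoms: none
Why: Buffered Dess–Martin oxidation should give the aldehyde without over-oxidation or damage to the acid-sensitive furan.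

Step 9
Reactants: 16 (E)-7-(furan-3-yl)-4-methylhept-4-enal
Product: 17 3-[(3E,7Z)-8-iodo-4-methylnona-3,7-dien-1-yl]furan
Conditions: EtPPh3I, n-BuLi, THF, rt; I2, −78 °C; NaN(SiMe3)2, −20 °C; then 16, −78 to −20 °C
Reagents that add atoms: ethyltriphenylphosphonium iodide, CC[P+](c1ccccc1)(c1ccccc1)c1ccccc1.[I-]; iodine, II
Why: Stork–Zhao olefination with the α-iodo ylide should give the trisubstituted (Z)-vinyl iodide (iodine cis to the chain) under kinetic control, which fixes the C11=C12 geometry.

Step 10
Reactants: 18 (R)-4-benzyl-3-propionyloxazolidin-2-one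
Product: 19 (R)-4-benzyl-3-[(S)-2-methylpent-4-enoyl]oxazolidin-2-one
Conditions: NaN(SiMe3)2 (1.1 equiv), THF, −78 °C; allyl iodide, −78 to −45 °C
Reagents that add atoms: allyl iodide, C=CCI
Why: Evans asymmetric alkylation: the chelated (Z)-sodium enolate should be allylated on the face opposite the benzyl group of the (R)-auxiliary, which sets the future C7 centre as (S).

Step 11
Reactants: 19 (R)-4-benzyl-3-[(S)-2-methylpent-4-enoyl]oxazolidin-2-one
Product: 20 (S)-2-methylpent-4-en-1-ol
Conditions: LiBH4, MeOH (1 equiv), Et2O, 0 °C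
Reagents that add atoms: none
Why: Reductive cleavage of the imide with LiBH4 should release the primary alcohol and the recoverable auxiliary without epimerisation or reduction of the alkene.

Step 12
Reactants: 20 (S)-2-methylpent-4-en-1-ol; 17 3-[(3E,7Z)-8-iodo-4-methylnona-3,7-dien-1-yl]furan
Product: 22 (2S,6Z,10E)-13-(furan-3-yl)-2,6,10-trimethyltrideca-6,10-dien-1-ol, via bis-boryl intermediate 21 (not isolated)
Conditions: 20, 9-BBN (2.2 equiv), THF, 0 °C to rt; then 17, Pd(dppf)Cl2 (5 mol %), Cs2CO3, DMF/H2O, rt
Reagents that add atoms: none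
Why: Hydroboration of the terminal alkene with 9-BBN (a further equivalent is taken up by the hydroxyl as a borinate that is hydrolysed on work-up) and B-alkyl Suzuki–Miyaura coupling with retention at the (Z)-vinyl iodide should form C10–C11 and complete the chain.

Step 13
Reactants: 22 (2S,6Z,10E)-13-(furan-3-yl)-2,6,10-trimethyltrideca-6,10-dien-1-ol
Product: 23 (2S,6Z,10E)-13-(furan-3-yl)-2,6,10-trimethyltrideca-6,10-dienal
Conditions: Dess–Martin periodinane, NaHCO3, CH2Cl2, 0 °C to rt; used crude
Reagents that add atoms: none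
Why: Buffered Dess–Martin oxidation should give the α-branched aldehyde without epimerisation at C7, and the crude aldehyde is used at once.

Step 14
Reactants: 8 allyl 5-(diethoxyphosphoryl)-3-methyl-2,4-dioxotetrahydrofuran-3-carboxylate; 23 (2S,6Z,10E)-13-(furan-3-yl)-2,6,10-trimethyltrideca-6,10-dienal
Product: 24 allyl (5Z)-5-[(2S,6Z,10E)-13-(furan-3-yl)-2,6,10-trimethyltrideca-6,10-dien-1-ylidene]-3-methyl-2,4-dioxotetrahydrofuran-3-carboxylate
Conditions: LiCl, iPr2NEt, MeCN, 0 °C to rt
Reagents that add atoms: none
Why: Horner–Wadsworth–Emmons olefination under Masamune–Roush conditions (LiCl with an amine base) should convert the β-keto phosphonate and the aldehyde into the enone with the C4 carbonyl trans to the chain, that is the (Z)-C5=C6 alkene, mildly enough to keep C7 intact.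

Step 15
Reactants: 24 allyl (5Z)-5-[(2S,6Z,10E)-13-(furan-3-yl)-2,6,10-trimethyltrideca-6,10-dien-1-ylidene]-3-methyl-2,4-dioxotetrahydrofuran-3-carboxylate
Product: 26 (5Z)-5-[(2S,6Z,10E)-13-(furan-3-yl)-2,6,10-trimethyltrideca-6,10-dien-1-ylidene]-4-hydroxy-3-methylfuran-2(5H)-one, via β-keto acid 25 (not isolated)
Conditions: Pd(OAc)2 (5 mol %), PPh3 (20 mol %), HCO2H, Et3N, THF, rt; then pH 3 buffer
Reagents that add atoms: none
Why: Tsuji deallylation: zerovalent palladium formed in situ should ionise the allyl ester, formate should reduce the allyl fragment to propene, and the β-keto acid 25 should lose CO2 and enolise to the tetronic acid, any (E)-isomer being expected to equilibrate to the more stable (Z)-alkene.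

**Compound list**

1 | 2,2,5-trimethyl-1,3-dioxane-4,6-dione | CC1C(=O)OC(C)(C)OC1=O | starting material
2 | allyl alcohol | C=CCO | starting material
3 | 3-(allyloxy)-2-methyl-3-oxopropanoic acid (racemic) | CC(C(=O)O)C(=O)OCC=C | intermediate
4 | diethyl (hydroxymethyl)phosphonate | CCOP(=O)(CO)OCC | starting material
5 | 1-allyl 3-[(diethoxyphosphoryl)methyl] 2-methylpropanedioate (racemic) | CCOP(=O)(COC(=O)C(C)C(=O)OCC=C)OCC | intermediate
6 | 1,1-diallyl 1-[(diethoxyphosphoryl)methyl] ethane-1,1,1-tricarboxylate | CCOP(=O)(COC(=O)C(C)(C(=O)OCC=C)C(=O)OCC=C)OCC | intermediate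
7 | α-lithio derivative of 6 (lithium on the P–CH–O carbon) | [Li]C(OC(=O)C(C)(C(=O)OCC=C)C(=O)OCC=C)P(=O)(OCC)OCC | intermediate
8 | allyl 5-(diethoxyphosphoryl)-3-methyl-2,4-dioxotetrahydrofuran-3-carboxylate (mixture of diastereomers) | CCOP(=O)(OCC)C1OC(=O)C(C)(C(=O)OCC=C)C1=O | intermediate
9 | furan-3-carbaldehyde | O=Cc1ccoc1 | starting material
10 | 3-vinylfuran | C=Cc1ccoc1 | intermediate
11 | pent-4-yn-1-ol | C#CCCCO | starting material
12 | dimethyl[(1E)-5-(dimethylalumanyloxy)-2-methylpent-1-en-1-yl]alumane | C[Al](C)/C=C(\C)CCCO[Al](C)C | intermediate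
13 | (E)-5-iodo-4-methylpent-4-en-1-ol | OCCC/C(C)=C/I | intermediate
14 | 9-[2-(furan-3-yl)ethyl]-9-borabicyclo[3.3.1]nonane | C(Cc1ccoc1)B1C2CCCC1CCC2 | intermediate
15 | (E)-7-(furan-3-yl)-4-methylhept-4-en-1-ol | OCCC/C(C)=C/CCc1ccoc1 | intermediate
16 | (E)-7-(furan-3-yl)-4-methylhept-4-enal | O=CCC/C(C)=C/CCc1ccoc1 | intermediate
17 | 3-[(3E,7Z)-8-iodo-4-methylnona-3,7-dien-1-yl]furan | I/C(C)=C\CC/C(C)=C/CCc1ccoc1 | intermediate
18 | (R)-4-benzyl-3-propionyloxazolidin-2-one | CCC(=O)N1[C@H](Cc2ccccc2)COC1=O | starting material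
19 | (R)-4-benzyl-3-[(S)-2-methylpent-4-enoyl]oxazolidin-2-one | C=CC[C@H](C)C(=O)N1[C@H](Cc2ccccc2)COC1=O | intermediate
20 | (S)-2-methylpent-4-en-1-ol | OC[C@@H](C)CC=C | intermediate
21 | 9-[(4S)-5-(9-borabicyclo[3.3.1]nonan-9-yloxy)-4-methylpentyl]-9-borabicyclo[3.3.1]nonane | C1CC2CCCC(C1)B2OC[C@@H](C)CCCB1C2CCCC1CCC2 | intermediate
22 | (2S,6Z,10E)-13-(furan-3-yl)-2,6,10-trimethyltrideca-6,10-dien-1-ol | OC[C@@H](C)CCC/C(C)=C\CC/C(C)=C/CCc1ccoc1 | intermediate
23 | (2S,6Z,10E)-13-(furan-3-yl)-2,6,10-trimethyltrideca-6,10-dienal | O=C[C@@H](C)CCC/C(C)=C\CC/C(C)=C/CCc1ccoc1 | intermediate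
24 | allyl (5Z)-5-[(2S,6Z,10E)-13-(furan-3-yl)-2,6,10-trimethyltrideca-6,10-dien-1-ylidene]-3-methyl-2,4-dioxotetrahydrofuran-3-carboxylate (both C3 epimers) | C=CCOC(=O)C1(C)C(=O)/C(=C/[C@@H](C)CCC/C(C)=C\CC/C(C)=C/CCc2ccoc2)OC1=O | intermediate
25 | (5Z)-5-[(2S,6Z,10E)-13-(furan-3-yl)-2,6,10-trimethyltrideca-6,10-dien-1-ylidene]-3-methyl-2,4-dioxotetrahydrofuran-3-carboxylic acid | OC(=O)C1(C)C(=O)/C(=C/[C@@H](C)CCC/C(C)=C\CC/C(C)=C/CCc2ccoc2)OC1=O | intermediate
26 | (5Z)-5-[(2S,6Z,10E)-13-(furan-3-yl)-2,6,10-trimethyltrideca-6,10-dien-1-ylidene]-4-hydroxy-3-methylfuran-2(5H)-one | CC1=C(O)/C(=C/[C@@H](C)CCC/C(C)=C\CC/C(C)=C/CCc2ccoc2)OC1=O | target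

**Step count and risks**

Total steps: 15. Longest linear sequence: 8 steps (11 → 13 → 15 → 16 → 17 → 22 → 23 → 24 → 26; the branch from 9 is equally long).

Steps most likely to fail:

Step 4 (proposed new method). The α-lithiated phosphonate may be diverted by a 1,2-acyl shift followed by phosphonate-to-phosphate migration, or the closed ring may be reopened by allyloxide (retro-Claisen) before it is enolised. The fallback uses known tetronate chemistry, sets out from aldehyde 23 and comes back at the target 26 without needing 8. Commercial 3-methyltetronic acid (CC1=C(O)COC1=O) is O-methylated (dimethyl sulfate, K2CO3, acetone) to 4-methoxy-3-methylfuran-2(5H)-one F1. Its C5 lithium enolate (LiN(iPr)2, THF, −78 °C) is added to 23 to give the aldol adduct 5-[(2S,6Z,10E)-13-(furan-3-yl)-1-hydroxy-2,6,10-trimethyltrideca-6,10-dien-1-yl]-4-methoxy-3-methylfuran-2(5H)-one F2. Mesylation (MsCl, Et3N, CH2Cl2) gives the methanesulfonate F3, and elimination with DBU should give the (Z)-ylidene methyl tetronate (5Z)-5-[(2S,6Z,10E)-13-(furan-3-yl)-2,6,10-trimethyltrideca-6,10-dien-1-ylidene]-4-methoxy-3-methylfuran-2(5H)-one F4. O-Demethylation with LiSPr in HMPA at rt then gives 26.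

Step 14. The oxygen-substituted, hindered phosphonate anion may add slowly to the α-branched aldehyde, and the non-enolisable tricarbonyl product may suffer retro-Claisen opening or conjugate addition under the basic conditions, with loss of geometric control. The fallback sets out from 8 (with 23) and comes back at 26, changing the order of events so that no tricarbonyl enone is formed. The allyl carboxylate of 8 is removed first (Pd(OAc)2, PPh3, HCO2H, Et3N, THF) to give 5-(diethoxyphosphoryl)-4-hydroxy-3-methylfuran-2(5H)-one F5. Its dianion (LiN(SiMe3)2, 2.2 equiv, THF, −78 °C) is then condensed with 23 in a Horner–Wadsworth–Emmons reaction and acidified to give 26 directly.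

Step 9. Z selectivity may erode and iodine may be lost in the α-iodo ylide olefination (formation of the iodine-free alkene or of the 1,1-diiodoalkene). The fallback sets out from aldehyde 16 and comes back at 22. Dibromo-olefination (CBr4, PPh3, CH2Cl2, 0 °C) gives 3-[(3E)-8,8-dibromo-4-methylocta-3,7-dien-1-yl]furan F6. A trans-selective Negishi monomethylation (MeZnCl, Pd[P(t-Bu)3]2 cat., THF), in which the C–Br bond trans to the chain reacts first, gives 3-[(3E,7Z)-8-bromo-4-methylnona-3,7-dien-1-yl]furan F7 with bromine cis to the chain. F7 takes the place of 17 in the coupling of step 12 to give 22.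

Further compounds
F1 | step 4 | 4-methoxy-3-methylfuran-2(5H)-one | COC1=C(C)C(=O)OC1
F2 | step 4 | 5-[(2S,6Z,10E)-13-(furan-3-yl)-1-hydroxy-2,6,10-trimethyltrideca-6,10-dien-1-yl]-4-methoxy-3-methylfuran-2(5H)-one | COC1=C(C)C(=O)OC1C(O)[C@@H](C)CCC/C(C)=C\CC/C(C)=C/CCc1ccoc1
F3 | step 4 | methanesulfonate of F2 | COC1=C(C)C(=O)OC1C(OS(C)(=O)=O)[C@@H](C)CCC/C(C)=C\CC/C(C)=C/CCc1ccoc1
F4 | step 4 | (5Z)-5-[(2S,6Z,10E)-13-(furan-3-yl)-2,6,10-trimethyltrideca-6,10-dien-1-ylidene]-4-methoxy-3-methylfuran-2(5H)-one | COC1=C(C)C(=O)O/C1=C\[C@@H](C)CCC/C(C)=C\CC/C(C)=C/CCc1ccoc1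
F5 | step 14 | 5-(diethoxyphosphoryl)-4-hydroxy-3-methylfuran-2(5H)-one | CCOP(=O)(OCC)C1OC(=O)C(C)=C1O
F6 | step 9 | 3-[(3E)-8,8-dibromo-4-methylocta-3,7-dien-1-yl]furan | BrC(Br)=CCC/C(C)=C/CCc1ccoc1
F7 | step 9 | 3-[(3E,7Z)-8-bromo-4-methylnona-3,7-dien-1-yl]furan | Br/C(C)=C\CC/C(C)=C/CCc1ccoc1
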